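**Plan**
- Retrosynthetic cuts: C11=C12 and C11'=C12' (Wittig), then C7=C8 (Horner–Wadsworth–Emmons), which leaves a C10 end group (carotenoid locants throughout).
- Enabling feature: re-tying C7 to the oxygen on C1 turns the end group into a cis-fused 3-oxabicyclo[3.3.0]octane (oxolane C6–C7–O–C1–C2 fused to cyclopentane C2–C3–C4–C5–C6). That carbocycle is one but-2-ynyl unit, one vinyl group and one CO, cut at C2–C6, C3–C4 and C4–C5; the C7–O bond is cut last.
- Forward order: ether, then both rings in one Pauson–Khand step, H onto C6 and O onto C5, removal of the C4 oxygen, oxidation of C7 to the lactone/lactol, opening of the oxolane by olefination, C15 phosphonium salt, and union with a C25 aldehyde made from pseudoionone and the C10 dialdehyde.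
- Stereochemistry: C2 from the chiral rhodium catalyst; C6 from the forced cis ring fusion; C5 from oxidation on the convex face; E double bonds from HWE/Wittig selectivity plus thermal equilibration.

Key step: step 2

Assumption: (R)-BINAP is written for step 2; which antipode of the ligand gives the (R)-enone 5 on this gem-dimethyl substrate has to be settled in the first run, and the mirror-image ligand is used if the sense is the opposite.

Naming: bicyclic intermediates are named as 3-oxabicyclo[3.3.0]octanes; their locants 1, 2, 4, 5, 6, 7, 8 correspond to carotenoid C6, C7, C1, C2, C3, C4, C5.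

**Step 1**
Reactants: 1 2-methylbut-3-en-2-ol; 2 1-bromobut-2-yne
Product: 4 3-(but-2-yn-1-yloxy)-3-methylbut-1-ene, via sodium alkoxide 3 (not isolated)
Conditions: NaH (1.2 equiv), THF/DMF, 0 °C; then 2, Bu4NI (cat.), 0 to 23 °C
Reagents that add atoms: none
Why: Williamson ether synthesis; the tertiary alkoxide displaces bromide at the primary propargylic carbon by SN2, and the bromide has no sp3 β-hydrogen that could be lost by elimination.

**Step 2**
Reactants: 4 3-(but-2-yn-1-yloxy)-3-methylbut-1-ene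
Product: 5 (5R)-4,4,8-trimethyl-3-oxabicyclo[3.3.0]oct-1(8)-en-7-one
Conditions: [RhCl(CO)2]2 (3 mol %), (R)-BINAP (9 mol %), AgOSO2CF3 (12 mol %), CO (1 atm), THF, 90 °C, sealed vessel
Reagents that add atoms: carbon monoxide, [C-]#[O+]
Why: This is a Pauson–Khand reaction in its enantioselective intramolecular form, catalysed by a cationic bisphosphine carbonyl complex of monovalent rhodium, a reaction type established for oxygen-tethered 1,6-enynes with a substituted alkyne terminus. The enyne chelates the metal and undergoes oxidative cyclisation to a rhodacyclopentene of trivalent rhodium, which forms C2–C6 and closes the oxolane in the 5-exo mode with respect to both the alkyne and the alkene. CO then inserts into a Rh–C bond and C–C reductive elimination closes the cyclopentenone as the (2+2+1) sum of alkyne, alkene and CO, forming C3–C4 and C4–C5. The only new stereocentre, C2, is set when the chiral ligand pocket selects one face of the monosubstituted alkene during oxidative cyclisation. The three-atom tether fixes the regiochemistry, placing the alkyne methyl on C5 next to the carbonyl and allowing only the fused bicycle. The step needs face selectivity and a reactive fold of the chain; the substituted alkyne terminus supports the former and the gem-dimethyl group on C1 (Thorpe–Ingold effect) secures the latter.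

**Step 3**
Reactants: 5 (5R)-4,4,8-trimethyl-3-oxabicyclo[3.3.0]oct-1(8)-en-7-one
Product: 6 (1R,5R)-4,4,8-trimethyl-7-(triethylsilyloxy)-3-oxabicyclo[3.3.0]oct-7-ene
Conditions: Et3SiH (2 equiv), RhCl(PPh3)3 (3 mol %), PhMe, 70 °C
Reagents that add atoms: triethylsilane, CC[SiH](CC)CC
Why: Rhodium-catalysed 1,4-hydrosilylation of an enone (known also for fully substituted enones) should deliver hydride to C6 on the face of H-2, since only that gives the strain-free cis-fused bicycle, while silicon ends on oxygen and fixes the enol ether at C4=C5.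

**Step 4**
Reactants: 6 (1R,5R)-4,4,8-trimethyl-7-(triethylsilyloxy)-3-oxabicyclo[3.3.0]oct-7-ene
Product: 8 (1S,5R,8S)-4,4,8-trimethyl-8-(triethylsilyloxy)-3-oxabicyclo[3.3.0]octan-7-one, via silyloxy epoxide 7 (not isolated)
Conditions: mCPBA (1.1 equiv), NaHCO3 (3 equiv), CH2Cl2, −20 to 0 °C; aq. Na2S2O3/NaHCO3 work-up
Reagents that add atoms: 3-chloroperbenzoic acid (mCPBA), OOC(=O)c1cccc(Cl)c1
Why: Rubottom oxidation; the peracid should epoxidise the electron-rich enol ether on the convex face (anti to the C6–C7 bond), and opening of the silyloxy epoxide with 1,4-silyl shift then places the C5 oxygen trans to C7, the bicarbonate buffer keeping the triethylsilyl group on it.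

**Step 5**
Reactants: 8 (1S,5R,8S)-4,4,8-trimethyl-8-(triethylsilyloxy)-3-oxabicyclo[3.3.0]octan-7-one
Product: 10 (1S,5R,8S)-4,4,8-trimethyl-8-(triethylsilyloxy)-3-oxabicyclo[3.3.0]oct-6-en-7-yl trifluoromethanesulfonate, via potassium enolate 9 (not isolated)
Conditions: KN(SiMe3)2 (1.15 equiv), THF, −78 °C; PhNTf2 (1.2 equiv), −78 to 0 °C
Reagents that add atoms: N-phenylbis(trifluoromethanesulfonimide) (PhNTf2), O=S(=O)(N(c1ccccc1)S(=O)(=O)C(F)(F)F)C(F)(F)F
Why: Enol triflate formation; C5 is quaternary, so the amide base can enolise only towards C3, and the enolate is trapped on oxygen at low temperature before silyl migration can compete.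

**Step 6**
Reactants: 10 (1S,5R,8S)-4,4,8-trimethyl-8-(triethylsilyloxy)-3-oxabicyclo[3.3.0]oct-6-en-7-yl trifluoromethanesulfonate
Product: 11 (1S,5R,8R)-4,4,8-trimethyl-8-(triethylsilyloxy)-3-oxabicyclo[3.3.0]oct-6-ene
Conditions: Pd(OAc)2 (5 mol %), PPh3 (10 mol %), HCO2H (2 equiv), Bu3N (3 equiv), DMF, 60 °C
Reagents that add atoms: none
Why: Palladium-catalysed formate reduction of a vinyl triflate (oxidative addition to zerovalent palladium, formate exchange, loss of CO2, C–H reductive elimination) replaces the C4 oxygen by hydrogen without touching the ether or the silyl ether.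

**Step 7**
Reactants: 11 (1S,5R,8R)-4,4,8-trimethyl-8-(triethylsilyloxy)-3-oxabicyclo[3.3.0]oct-6-ene
Product: 12 (1S,5R,8R)-4,4,8-trimethyl-8-(triethylsilyloxy)-3-oxabicyclo[3.3.0]octane
Conditions: H2 (1 atm), 10 % Pd/C, EtOAc, 23 °C
Reagents that add atoms: none
Why: Heterogeneous hydrogenation of an unhindered disubstituted cyclopentene; no stereocentre is formed and both ethers are inert.

**Step 8**
Reactants: 12 (1S,5R,8R)-4,4,8-trimethyl-8-(triethylsilyloxy)-3-oxabicyclo[3.3.0]octane
Product: 13 (1R,5R,8R)-4,4,8-trimethyl-8-(triethylsilyloxy)-3-oxabicyclo[3.3.0]octan-2-one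
Conditions: RuCl3·xH2O (5 mol %), NaIO4 (4 equiv), CCl4/MeCN/H2O 2:2:3, 23 °C
Reagents that add atoms: sodium periodate (oxygen donor through RuO4), [Na+].[O-]I(=O)(=O)=O
Why: Ruthenium tetroxide oxidation of an ether to a lactone; C7 is the only hydrogen-bearing carbon next to the ring oxygen (C1 is quaternary), and the silylated tertiary oxygen on C5 has no α-hydrogen.

**Step 9**
Reactants: 13 (1R,5R,8R)-4,4,8-trimethyl-8-(triethylsilyloxy)-3-oxabicyclo[3.3.0]octan-2-one
Product: 14 (1R,5R,8R)-4,4,8-trimethyl-8-(triethylsilyloxy)-3-oxabicyclo[3.3.0]octan-2-ol (both C7 anomers)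
Conditions: i-Bu2AlH (1.1 equiv), CH2Cl2, −78 °C; aq. potassium sodium tartrate KNaC4H4O6
Reagents that add atoms: none
Why: Partial reduction of a γ-lactone; the aluminium hemiacetal persists at low temperature and gives the lactol on work-up, with C6 locked by the cis-fused ring.

**Step 10**
Reactants: 14 lactol (1R,5R,8R)-4,4,8-trimethyl-8-(triethylsilyloxy)-3-oxabicyclo[3.3.0]octan-2-ol; 15 triethyl (E)-3-methyl-4-phosphonobut-2-enoate
Product: 18 ethyl (2E,4E)-5-[(1R,2R,5R)-5-(2-hydroxypropan-2-yl)-2-methyl-2-(triethylsilyloxy)cyclopentyl]-3-methylpenta-2,4-dienoate, via lithiated phosphonate 16 (not isolated), via open-chain hydroxy aldehyde 17 (not isolated)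
Conditions: 15 (3 equiv), LiN(SiMe3)2 (2.9 equiv), THF/DMPU, −78 °C; add 14, −78 to 0 °C
Reagents that add atoms: none
Why: Horner–Wadsworth–Emmons olefination of a lactol through its open hydroxy aldehyde; the stabilised vinylogous anion should give the E C7=C8 bond and add to the aldehyde faster than it enolises C6, while the silyl ether on C5 blocks retro-aldol cleavage.

**Step 11**
Reactants: 18 ethyl (2E,4E)-5-[(1R,2R,5R)-5-(2-hydroxypropan-2-yl)-2-methyl-2-(triethylsilyloxy)cyclopentyl]-3-methylpenta-2,4-dienoate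
Product: 19 (2E,4E)-5-[(1R,2R,5R)-5-(2-hydroxypropan-2-yl)-2-methyl-2-(triethylsilyloxy)cyclopentyl]-3-methylpenta-2,4-dien-1-ol
Conditions: i-Bu2AlH (3.5 equiv), CH2Cl2, −78 to −20 °C; aq. potassium sodium tartrate KNaC4H4O6
Reagents that add atoms: none
Why: 1,2-Reduction of a conjugated ester to the primary dienyl alcohol; the silyl ether and the tertiary alcohol (as its aluminium alkoxide) are not affected.

**Step 12**
Reactants: 19 (2E,4E)-5-[(1R,2R,5R)-5-(2-hydroxypropan-2-yl)-2-methyl-2-(triethylsilyloxy)cyclopentyl]-3-methylpenta-2,4-dien-1-ol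
Product: 20 (2E,4E)-5-[(1R,2R,5R)-2-hydroxy-5-(2-hydroxypropan-2-yl)-2-methylcyclopentyl]-3-methylpenta-2,4-dien-1-ol
Conditions: Bu4NF (2 equiv), THF, 23 to 40 °C
Reagents that add atoms: none
Why: Fluoride cleavage of the tertiary triethylsilyl ether under non-ionising conditions, so that the acidic step that follows runs on one defined triol.

**Step 13**
Reactants: 20 (2E,4E)-5-[(1R,2R,5R)-2-hydroxy-5-(2-hydroxypropan-2-yl)-2-methylcyclopentyl]-3-methylpenta-2,4-dien-1-ol
Product: 21 [(2E,4E)-5-[(1R,2R,5R)-2-hydroxy-5-(2-hydroxypropan-2-yl)-2-methylcyclopentyl]-3-methylpenta-2,4-dien-1-yl]triphenylphosphonium bromide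
Conditions: PPh3·HBr (1.05 equiv), MeOH, 0 to 23 °C; precipitation from EtOAc
Reagents that add atoms: triphenylphosphine hydrobromide, Br.c1ccc(cc1)P(c1ccccc1)c1ccccc1
Why: Phosphonium salt formation from a dienylic alcohol, as in classical C15 carotenoid salts; the protonated alcohol ionises to a pentadienyl cation that PPh3 captures irreversibly at the unhindered terminus C11, any ether formed reversibly by the C1 hydroxyl at C7 re-ionises, and the saturated tertiary alcohols do not ionise.

**Step 14**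
Reactants: 22 pseudoionone
Product: 23 (4E,6E)-3,7,11-trimethyldodeca-1,4,6,10-tetraen-3-ol (racemic)
Conditions: CH2=CHMgBr (1.3 equiv), THF, 0 °C; aq. NH4Cl
Reagents that add atoms: vinylmagnesium bromide, C=C[Mg]Br
Why: Grignard 1,2-addition to the dienone carbonyl; the carbinol centre is racemic and disappears in the next step.

**Step 15**
Reactants: 23 (4E,6E)-3,7,11-trimethyldodeca-1,4,6,10-tetraen-3-ol
Product: 24 [(2E,4E,6E)-3,7,11-trimethyldodeca-2,4,6,10-tetraen-1-yl]triphenylphosphonium bromide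
Conditions: PPh3·HBr (1.0 equiv), MeOH, 23 °C
Reagents that add atoms: triphenylphosphine hydrobromide, Br.c1ccc(cc1)P(c1ccccc1)c1ccccc1
Why: Acid-mediated ionisation of the tertiary bis-allylic alcohol with allylic transposition (SN1'); PPh3 adds at the primary terminus to give the conjugated E salt.

**Step 16**
Reactants: 24 [(2E,4E,6E)-3,7,11-trimethyldodeca-2,4,6,10-tetraen-1-yl]triphenylphosphonium bromide; 25 (2E,4E,6E)-2,7-dimethylocta-2,4,6-trienedial
Product: 27 (2E,4E,6E,8E,10E,12E,14E)-2,7,11,15,19-pentamethylicosa-2,4,6,8,10,12,14,18-octaenal, via ylide 26 (not isolated)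
Conditions: 25 (2 equiv), NaOMe (1.1 equiv), CH2Cl2/MeOH, 0 to 23 °C; then heptane, reflux, crystallisation
Reagents that add atoms: none
Why: Wittig reaction forming C11'=C12'; excess dialdehyde should limit the reaction to one aldehyde group, and the hindered Z isomer at the new bond equilibrates to E on heating.

**Step 17**
Reactants: 21 end-group C15 phosphonium bromide; 27 C25 aldehyde
Product: 29 (all-E,2R,5R,6R)-2,6-cyclolycopene-1,5-diol (CNP0169920.2), via ylide 28 (not isolated)
Conditions: 21 (1.2 equiv), NaOMe (1.5 equiv), CH2Cl2/MeOH, 23 °C, N2, dark; then heptane, reflux, crystallisation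
Reagents that add atoms: none
Why: Wittig reaction forming C11=C12; the P–CH2 group is far more acidic than the tertiary alcohols, so these need no protection, and the labile 11Z isomer should convert to all-E on heating.

**Compound list**
1 | 2-methylbut-3-en-2-ol | CC(C)(O)C=C | starting material
2 | 1-bromobut-2-yne | CC#CCBr | starting material
3 | sodium 2-methylbut-3-en-2-olate (not isolated) | CC(C)([O-])C=C.[Na+] | intermediate
4 | 3-(but-2-yn-1-yloxy)-3-methylbut-1-ene | CC#CCOC(C)(C)C=C | intermediate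
5 | (5R)-4,4,8-trimethyl-3-oxabicyclo[3.3.0]oct-1(8)-en-7-one | CC1=C2COC(C)(C)[C@@H]2CC1=O | intermediate
6 | (1R,5R)-4,4,8-trimethyl-7-(triethylsilyloxy)-3-oxabicyclo[3.3.0]oct-7-ene | O1C[C@@H]2[C@H](C1(C)C)CC(O[Si](CC)(CC)CC)=C2C | intermediate
7 | 7,8-epoxide of 6, oxygen on the convex face (not isolated) | O1C[C@@H]2[C@H](C1(C)C)C[C@@]3(O[Si](CC)(CC)CC)O[C@@]23C | intermediate
8 | (1S,5R,8S)-4,4,8-trimethyl-8-(triethylsilyloxy)-3-oxabicyclo[3.3.0]octan-7-one | O1C[C@@H]2[C@H](C1(C)C)CC(=O)[C@@]2(C)O[Si](CC)(CC)CC | intermediate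
9 | potassium enolate of 8, C3=C4 in carotenoid locants (not isolated) | O1C[C@@H]2[C@H](C1(C)C)C=C([O-])[C@@]2(C)O[Si](CC)(CC)CC.[K+] | intermediate
10 | (1S,5R,8S)-4,4,8-trimethyl-8-(triethylsilyloxy)-3-oxabicyclo[3.3.0]oct-6-en-7-yl trifluoromethanesulfonate | O1C[C@@H]2[C@H](C1(C)C)C=C(OS(=O)(=O)C(F)(F)F)[C@@]2(C)O[Si](CC)(CC)CC | intermediate
11 | (1S,5R,8R)-4,4,8-trimethyl-8-(triethylsilyloxy)-3-oxabicyclo[3.3.0]oct-6-ene | O1C[C@@H]2[C@H](C1(C)C)C=C[C@@]2(C)O[Si](CC)(CC)CC | intermediate
12 | (1S,5R,8R)-4,4,8-trimethyl-8-(triethylsilyloxy)-3-oxabicyclo[3.3.0]octane | O1C[C@@H]2[C@H](C1(C)C)CC[C@@]2(C)O[Si](CC)(CC)CC | intermediate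
13 | (1R,5R,8R)-4,4,8-trimethyl-8-(triethylsilyloxy)-3-oxabicyclo[3.3.0]octan-2-one | O1C(=O)[C@@H]2[C@H](C1(C)C)CC[C@@]2(C)O[Si](CC)(CC)CC | intermediate
14 | (1R,5R,8R)-4,4,8-trimethyl-8-(triethylsilyloxy)-3-oxabicyclo[3.3.0]octan-2-ol (anomers) | O1C(O)[C@@H]2[C@H](C1(C)C)CC[C@@]2(C)O[Si](CC)(CC)CC | intermediate
15 | triethyl (E)-3-methyl-4-phosphonobut-2-enoate | CCOC(=O)/C=C(\C)CP(=O)(OCC)OCC | starting material
16 | lithium salt of 15, carbanion at C4 (not isolated) | CCOC(=O)/C=C(\C)[CH-]P(=O)(OCC)OCC.[Li+] | intermediate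
17 | (1R,2R,5R)-5-(2-hydroxypropan-2-yl)-2-methyl-2-(triethylsilyloxy)cyclopentane-1-carbaldehyde, open form of 14 (not isolated) | O=C[C@@H]1[C@H](C(C)(C)O)CC[C@@]1(C)O[Si](CC)(CC)CC | intermediate
18 | ethyl (2E,4E)-5-[(1R,2R,5R)-5-(2-hydroxypropan-2-yl)-2-methyl-2-(triethylsilyloxy)cyclopentyl]-3-methylpenta-2,4-dienoate | CCOC(=O)/C=C(C)/C=C/[C@@H]1[C@H](C(C)(C)O)CC[C@@]1(C)O[Si](CC)(CC)CC | intermediate
19 | (2E,4E)-5-[(1R,2R,5R)-5-(2-hydroxypropan-2-yl)-2-methyl-2-(triethylsilyloxy)cyclopentyl]-3-methylpenta-2,4-dien-1-ol | OC/C=C(C)/C=C/[C@@H]1[C@H](C(C)(C)O)CC[C@@]1(C)O[Si](CC)(CC)CC | intermediate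
20 | (2E,4E)-5-[(1R,2R,5R)-2-hydroxy-5-(2-hydroxypropan-2-yl)-2-methylcyclopentyl]-3-methylpenta-2,4-dien-1-ol | OC/C=C(C)/C=C/[C@@H]1[C@H](C(C)(C)O)CC[C@@]1(C)O | intermediate
21 | [(2E,4E)-5-[(1R,2R,5R)-2-hydroxy-5-(2-hydroxypropan-2-yl)-2-methylcyclopentyl]-3-methylpenta-2,4-dien-1-yl]triphenylphosphonium bromide | [Br-].C(/C=C(C)/C=C/[C@@H]1[C@H](C(C)(C)O)CC[C@@]1(C)O)[P+](c1ccccc1)(c1ccccc1)c1ccccc1 | intermediate
22 | pseudoionone, (3E,5E)-6,10-dimethylundeca-3,5,9-trien-2-one | CC(C)=CCC/C(C)=C/C=C/C(C)=O | starting material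
23 | (4E,6E)-3,7,11-trimethyldodeca-1,4,6,10-tetraen-3-ol (racemic) | CC(C)=CCC/C(C)=C/C=C/C(C)(O)C=C | intermediate
24 | [(2E,4E,6E)-3,7,11-trimethyldodeca-2,4,6,10-tetraen-1-yl]triphenylphosphonium bromide | CC(C)=CCC/C(C)=C/C=C/C(C)=C/C[P+](c1ccccc1)(c1ccccc1)c1ccccc1.[Br-] | intermediate
25 | (2E,4E,6E)-2,7-dimethylocta-2,4,6-trienedial (C10 dialdehyde) | O=C/C(C)=C/C=C/C=C(C)/C=O | starting material
26 | ylide of 24 (not isolated) | CC(C)=CCC/C(C)=C/C=C/C(C)=C/C=P(c1ccccc1)(c1ccccc1)c1ccccc1 | intermediate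
27 | (2E,4E,6E,8E,10E,12E,14E)-2,7,11,15,19-pentamethylicosa-2,4,6,8,10,12,14,18-octaenal (C25 aldehyde) | CC(C)=CCC/C(C)=C/C=C/C(C)=C/C=C/C(C)=C/C=C/C=C(C)/C=O | intermediate
28 | ylide of 21 (not isolated) | c1ccccc1P(c1ccccc1)(c1ccccc1)=C/C=C(C)/C=C/[C@@H]1[C@H](C(C)(C)O)CC[C@@]1(C)O | intermediate
29 | (all-E,2R,5R,6R)-2,6-cyclolycopene-1,5-diol | CC(C)=CCC/C(C)=C/C=C/C(C)=C/C=C/C(C)=C/C=C/C=C(C)/C=C/C=C(C)/C=C/[C@@H]1[C@H](C(C)(C)O)CC[C@@]1(C)O | target

**Step count**
Total: 17 steps. Longest linear sequence: 14 steps (steps 1–13, then step 17).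

**Steps most likely to fail**

Step 2. The ligand may discriminate the two alkene faces poorly, or turnover may be slow, because a quaternary carbon sits directly beside the alkene. Fallback, from 4: a stoichiometric, non-asymmetric Pauson–Khand reaction (Mo(CO)6, DMSO, PhMe, 100 °C) should give the racemic enone F1, which is resolved by preparative chromatography on a chiral stationary phase; the (R)-enantiomer is compound 5 and the route continues at step 3.

Step 10. The gem-dimethyl lactol may open too reluctantly, and in the open aldehyde the basic medium may epimerise C6 or eliminate the C5 silyloxy group. Fallback, from 14: a base-free Takai iodo-olefination (CrCl2, CHI3, THF) should convert the lactol into the (E)-vinyl iodide F2. Stille coupling of F2 with (E)-3-(tributylstannyl)but-2-en-1-ol (Pd(PPh3)4, CuI, DMF) then builds C8–C9 and gives dienol 19 directly, so the route is rejoined at 19 without 18 or step 11.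

Step 13. The acidic medium may divert the dienyl cation (capture at C7 by the C1 hydroxyl, loss of water from a tertiary alcohol, or proton loss to a retro-type triene). Fallback, from 19 with the silyl ether still in place: an Appel bromination (CBr4, PPh3, CH2Cl2, 0 °C) should give the dienyl bromide F3, which is displaced by PPh3 in EtOAc to give the silylated phosphonium bromide F4 without a free cation. F4 is deprotonated with NaOMe to its ylide F5, which condenses with 27 under the conditions of step 17 to give the silyl ether F6; Bu4NF in THF then releases 29.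

**Further compounds**
F1 | step 2 | racemic 4,4,8-trimethyl-3-oxabicyclo[3.3.0]oct-1(8)-en-7-one | CC1=C2COC(C)(C)C2CC1=O
F2 | step 10 | (E)-iodovinyl compound, C7=C8–I on the cyclopentane of 19 with ring stereocentres unchanged | I/C=C/[C@@H]1[C@H](C(C)(C)O)CC[C@@]1(C)O[Si](CC)(CC)CC
F3 | step 13 | primary dienyl bromide derived from 19 | BrC/C=C(C)/C=C/[C@@H]1[C@H](C(C)(C)O)CC[C@@]1(C)O[Si](CC)(CC)CC
F4 | step 13 | 5-O-triethylsilyl analogue of phosphonium bromide 21 | [Br-].C(/C=C(C)/C=C/[C@@H]1[C@H](C(C)(C)O)CC[C@@]1(C)O[Si](CC)(CC)CC)[P+](c1ccccc1)(c1ccccc1)c1ccccc1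
F5 | step 13 | ylide of F4 | c1ccccc1P(c1ccccc1)(c1ccccc1)=C/C=C(C)/C=C/[C@@H]1[C@H](C(C)(C)O)CC[C@@]1(C)O[Si](CC)(CC)CC
F6 | step 13 | 5-O-triethylsilyl ether of 29 | CC(C)=CCC/C(C)=C/C=C/C(C)=C/C=C/C(C)=C/C=C/C=C(C)/C=C/C=C(C)/C=C/[C@@H]1[C@H](C(C)(C)O)CC[C@@]1(C)O[Si](CC)(CC)CC
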